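The earlier runs and the new flask are calculated with made-up constants, and the scatter is random.

1. The autumn run, which held twice the coupling partner of the new flask on the same charge of solid substrate, was what I had to reason from.

- autumn: solid substrate 0.25 M; coupling partner 0.60 M; run made earlier
- flask: solid substrate 0.25 M; coupling partner 0.300 M; time 4.0 min

autumn run (percent of the solid substrate charged)

| time / s | target / % | solid substrate / % |
|---|---|---|
| 12.0 | 2 | 81 |
| 25.0 | 9 | 73 |
| 40.0 | 17 | 60 |
| 50.0 | 19 | 44 |
| 60.0 | 17 | 35 |
| 80.0 | 26 | 15 |

(standard deviation of a reading: 2 percentage points)

- amount of target in percent of the solid substrate charged, at 25 s, 80 s, 2.5 min and 4.0 min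

- solid substrate is a solid; its amount is given per volume of the solution
- at the start none of the solid substrate is in solution

2. In that run the solid fell from 81 % at 12.0 s to 15 % at 80.0 s, a loss of 0.971 % s⁻¹ of the charge. At that pace it would last until 95.5 s.

3. My first estimate read the gap, meaning what was neither solid nor target, as dissolved substrate. It grew from 18.0 % at 25.0 s to 59.0 % at 80.0 s.

4. The objection came from the target. If the gap set its rate, that rate should have climbed. Instead the readings gave 0.536 % s⁻¹ from 12.0 s to 40.0 s and 0.225 % s⁻¹ from there to 80.0 s, slower. So I dropped the gap. I took [dissolved substrate] as held roughly steady while solid remained, which leaves the coupling pseudo-first-order in [coupling partner].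

5. That gave me one quantity, the partner yield g, the target formed per second and per molar partner while solid lasts: 0.00542 M⁻¹ s⁻¹, from the last autumn reading.

6. But does [coupling partner] stay put? In the new flask g gave 4.06 % at 25 s and 13.0 % at 80 s, and that second amount costs 10.8 % of the partner. I kept [coupling partner] constant and accepted an error of that size.

7. My line ended with the solid, where it reached 15.5 %. I held that value for 2.5 min and 4.0 min, a weak guess, since no reading went past 80.0 s.

8. The forecast reasoned that “most substrate is waiting in solution” and gave 3 %, 17 %, 40 % and 58 %.

9. The new flask gave 5.10 %, 12.4 %, 10.2 % and 5.08 % at the four times.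

    starting material + coupling partner ⇌ target (K = 3.00 M⁻¹, k = 0.0810 M⁻¹ s⁻¹)
    starting material → side product (k = 0.00370 s⁻¹)
    solid substrate ⇌ starting material, rate k3*(cs3 - [starting material]) while solid is left; crystals form when [starting material] > cs3 (solubility = 0.0900 M, k = 0.0470 s⁻¹)
    2 starting material → homo dimer (k = 0.410 M⁻¹ s⁻¹)

In this flask starting material, the dissolved substrate, stood at 15.8 % after 0.400 min and 12.6 % after 2.00 min. For 0.400 min, g gives 3.90 % of target, and the flask held 4.87 %. After 4.00 min the flask held 80.1 % of the charge as homo dimer, counted in substrate units, and 5.08 % as target.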